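The disconnection is the bond between aryl C1 and the β-carbon of the propanoate, made by joining two electrophilic carbons: a nickel-catalysed electroreductive conjugate addition of an aryl bromide to octadecyl acrylate. In one cathode-driven operation the complete C21 ester side chain, already at the saturated oxidation level, is attached to the crowded position beside an oxygen of the contiguously 1,2,3,4-substituted benzene ring. The precursor is 1,3-bis(benzyloxy)-4-bromo-2-methoxybenzene. It comes from C2v-symmetric 2-methoxyresorcinol, whose equivalent C4 and C6 positions let bromination converge on one regioisomer. Commercial octadecyl acrylate is the partner.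

Key step: step 3

Remark: the target has no stereocentre and no stereogenic double bond, so it is achiral; the constitution alone defines the compound and no stereocontrol is needed.

Step 1
Reactants: 1 2-methoxybenzene-1,3-diol (2-methoxyresorcinol)
Product: 2 1,3-bis(benzyloxy)-2-methoxybenzene
Conditions: BnBr (2.3 equiv), K2CO3 (3 equiv), DMF, 60 °C
Reagents that add atoms: benzyl bromide, BrCc1ccccc1
Why: Williamson ether synthesis, in which both phenoxides are O-alkylated by the reactive benzylic bromide, masking the acidic OH groups that would protonate aryl–nickel species in step 3 with groups that later leave under neutral hydrogenolysis.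

Step 2
Reactants: 2 1,3-bis(benzyloxy)-2-methoxybenzene
Product: 3 1,3-bis(benzyloxy)-4-bromo-2-methoxybenzene
Conditions: NBS (1.02 equiv), MeCN, 0 °C to rt, dark
Reagents that add atoms: N-bromosuccinimide, O=C1CCC(=O)N1Br
Why: Electrophilic aromatic bromination, in which C4 (equivalent to C6) is para to one benzyloxy group and ortho to the other while the twisted central methoxy group activates C5 only weakly, so the polar NBS bromination should give the 4-bromide and the deactivating bromine should limit dibromination.

Step 3
Reactants: 3 1,3-bis(benzyloxy)-4-bromo-2-methoxybenzene; 4 octadecyl acrylate (octadecyl prop-2-enoate, 2 equiv)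
Product: 7 octadecyl 3-[2,4-bis(benzyloxy)-3-methoxyphenyl]propanoate, via arylnickel(II) bromide complex 5 (not isolated), via α-nickelated ester 6 (not isolated)
Conditions: NiBr2·3H2O (10 mol%), n-Bu4NBr/n-Bu4NI, H2O (2 equiv), DMF–pyridine 9:1, undivided cell, Fe anode, Ni-foam cathode, constant current (ca. 2.2 F/mol), 70 °C, Ar
Reagents that add atoms: none
Why: Cathodic reduction of Ni(II) gives a pyridine/acrylate-ligated Ni(0) that adds oxidatively into the C–Br bond of 3 to give 5, migratory insertion of coordinated 4 delivers the aryl group to the β-carbon to give 6, and protonolysis by the water present releases 7 and Ni(II), which is reduced again at the cathode while the iron anode is consumed. The closest known reaction type is the nickel-catalysed electroreductive conjugate addition (reductive Heck-type hydroarylation) of aryl bromides to acrylates in DMF–pyridine with a sacrificial anode, which accepts electron-rich and ortho-substituted aryl bromides. No ring is closed and no stereocentre is formed, since the C–Ni carbon of 6 ends as a CH2 group. The step needs regioselectivity for aryl transfer to the β-carbon, which the polarisation of the acrylate and the ester-stabilised C–Ni bond secure. It also needs chemoselectivity for insertion and protonolysis over hydrodebromination, biaryl formation and β-hydride elimination, which the excess of π-acceptor acrylate, the ortho-benzyloxy group that retards aryl–aryl coupling and the protic reducing medium should secure. The benzyl ethers, the methyl ether and the octadecyl ester lie well outside the mild potential of the Ni(II)/Ni(0) couple, and no acidic OH group is present.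

Step 4
Reactants: 7 octadecyl 3-[2,4-bis(benzyloxy)-3-methoxyphenyl]propanoate
Product: 8 octadecyl 3-(2,4-dihydroxy-3-methoxyphenyl)propanoate (target)
Conditions: H2 (1 atm), 10% Pd/C, THF–EtOAc 1:1, rt
Reagents that add atoms: none
Why: Heterogeneous hydrogenolysis of the two benzylic C–O bonds on Pd/C under neutral conditions at room temperature should leave the aryl methyl ether and the alkyl ester untouched and avoid the acid, base or heat that could make the freed C2 hydroxyl group lactonise onto the ester.

Compound list
1 | 2-methoxybenzene-1,3-diol (2-methoxyresorcinol) | COc1c(O)cccc1O | starting material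
2 | 1,3-bis(benzyloxy)-2-methoxybenzene | COc1c(OCc2ccccc2)cccc1OCc1ccccc1 | intermediate
3 | 1,3-bis(benzyloxy)-4-bromo-2-methoxybenzene | COc1c(OCc2ccccc2)ccc(Br)c1OCc1ccccc1 | intermediate
4 | octadecyl acrylate (octadecyl prop-2-enoate) | CCCCCCCCCCCCCCCCCCOC(=O)C=C | starting material
5 | [2,4-bis(benzyloxy)-3-methoxyphenyl]nickel(II) bromide (pyridine ligands omitted; not isolated) | COc1c(OCc2ccccc2)ccc([Ni]Br)c1OCc1ccccc1 | intermediate
6 | octadecyl 3-[2,4-bis(benzyloxy)-3-methoxyphenyl]-2-(bromonickelio)propanoate (C-bound nickel enolate, racemic at C2, pyridine ligands omitted; not isolated) | CCCCCCCCCCCCCCCCCCOC(=O)C([Ni]Br)Cc1ccc(OCc2ccccc2)c(OC)c1OCc1ccccc1 | intermediate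
7 | octadecyl 3-[2,4-bis(benzyloxy)-3-methoxyphenyl]propanoate | CCCCCCCCCCCCCCCCCCOC(=O)CCc1ccc(OCc2ccccc2)c(OC)c1OCc1ccccc1 | intermediate
8 | octadecyl 3-(2,4-dihydroxy-3-methoxyphenyl)propanoate | CCCCCCCCCCCCCCCCCCOC(=O)CCc1ccc(O)c(OC)c1O | target

Total step count: 4
Longest linear sequence: 4 steps (1 → 2 → 3 → 7 → 8)

Steps most likely to fail

Step 3. The electron-rich, ortho-substituted bromide may add slowly to Ni(0), so that hydrodebromination of the aryl–nickel species, biaryl homocoupling or cathodic oligomerisation of the acrylate take over. The fallback sets out from 3 and 4 and forms the same C1–Cβ bond by a Mizoroki–Heck reaction (Pd(OAc)2, P(o-tol)3, Et3N, DMF, 100 °C), which should give octadecyl (E)-3-[2,4-bis(benzyloxy)-3-methoxyphenyl]prop-2-enoate F1. Hydrogenation of F1 (H2, Pd/C, THF–EtOAc, rt) would then saturate the alkene and cleave both benzyl ethers in one operation, so the fallback comes back to the route at target 8.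

Step 2. Substitution may leak to C5 (para to the methoxy group), and radical bromination may occur at the benzylic CH2 groups. The fallback sets out from 1 and reverses the order of bromination and protection. In the free resorcinol the two hydroxyl groups dominate the directing effects, C5 is meta to both, and no benzylic position is present. n-Bu4NBr3 (1.0 equiv) in CH2Cl2–MeOH at 0 °C should give 4-bromo-2-methoxybenzene-1,3-diol F2. Double O-benzylation of F2 (BnBr, K2CO3, DMF, 60 °C) comes back to the route at 3.

Step 4. Hydrogenolysis may stall through poisoning of the palladium surface by traces of pyridine, nickel or iron carried over from the electrolysis, and forcing the reaction invites cyclisation of the freed ortho-phenol onto the ester. The fallback sets out from 7 and replaces the reductive cleavage by a Lewis-acid debenzylation with a cation scavenger (BCl3, pentamethylbenzene, CH2Cl2, −78 °C, then aqueous NaHCO3). This does not depend on a catalyst surface, is run cold enough to spare the aryl methyl ether and the ester, and comes back to the route at 8. It makes no new compound (F0).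

Further compounds
F1 | step 3 | octadecyl (E)-3-[2,4-bis(benzyloxy)-3-methoxyphenyl]prop-2-enoate | CCCCCCCCCCCCCCCCCCOC(=O)/C=C/c1ccc(OCc2ccccc2)c(OC)c1OCc1ccccc1
F2 | step 2 | 4-bromo-2-methoxybenzene-1,3-diol | COc1c(O)ccc(Br)c1O
F0 | step 4 | none | none
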